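**Plan**

- Numbering (cembrane): C1 is the ring CH that carries the lactone α-carbon C15, C2 the lactone O–CH, C9 the CH–OAc, C16 the lactone carbonyl, C17 the exo-methylene carbon.
- Enabling feature: in the α-methylene-γ-lactone fused to the 14-membered carbocycle, C1 is both the β-carbon of the C15=C17 acceptor and the carrier of ring methylene C14. The last bond made is therefore C1–C14: a C14 radical adds to C1 of a 3-(phenylsulfonylmethyl)butenolide and loss of PhSO2• creates C15=C17 in the same event.
- Earlier cuts: C1–C2 plus the lactone C–O (alkenylchromium addition of a β-iodoacrylate to a C2 enal, then lactonisation), C13–C14 (methylenation, hydroboration), C11=C12 (cross-metathesis with methacrolein), C9–C10 (allylboration); C2–C9 with the C4 and C8 methyls is geraniol.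
- Forward order: the geraniol chain is grown linearly to C14, the butenolide (lactone ring) is attached, and the 14-membered ring closes in the last step with the C9 acetate already in place.
- Stereochemistry: C9 (R) by reagent control (pinene-derived allylborane), C2 (S) by ligand control in the chromium addition, C1 (R) by substrate control from C2 in the ring closure (trans lactone); the 3E, 7E and 11E olefins come from geraniol, E-selective SeO2 oxidation and E-selective metathesis.

Key step: step 16

Assumption: the (R)-configured valinol-derived oxazoline–sulfonamide ligand is taken to direct the alkenylchromium reagent to the Re face of the C2 enal in step 14; both antipodes are available, and the (S)-form would be used unchanged if a model coupling shows the opposite sense.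

**Route**

Step 1
Reactants: 1 geraniol
Product: 2 geranyl tert-butyldimethylsilyl ether
Conditions: TBSCl, imidazole, DMF, 0 °C to rt
Reagents that add atoms: tert-butyldimethylsilyl chloride, CC(C)(C)[Si](C)(C)Cl
Why: Imidazole-promoted silylation of a primary allylic alcohol is routine and masks C2–OH for the chain-building steps; no stereocenter is involved.

Step 2
Reactants: 2 geranyl tert-butyldimethylsilyl ether
Product: 3 (2E,6E)-8-(tert-butyldimethylsilyloxy)-2,6-dimethylocta-2,6-dien-1-ol
Conditions: SeO2 (0.1 equiv), t-BuOOH (3 equiv), salicylic acid (0.1 equiv), CH2Cl2, rt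
Reagents that add atoms: tert-butyl hydroperoxide, CC(C)(C)OO (terminal oxygen source); selenium dioxide, O=[Se]=O (catalytic oxygen carrier)
Why: Catalytic SeO2 allylic oxidation (ene reaction, then [2,3]-sigmatropic shift) attacks the more electron-rich distal trisubstituted olefin and oxidises its E-methyl group, as is established for geranyl ethers and esters; any aldehyde 4 formed by over-oxidation is carried into step 3.

Step 3
Reactants: 3 (2E,6E)-8-(tert-butyldimethylsilyloxy)-2,6-dimethylocta-2,6-dien-1-ol
Product: 4 (2E,6E)-8-(tert-butyldimethylsilyloxy)-2,6-dimethylocta-2,6-dienal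
Conditions: MnO2 (15 equiv), CH2Cl2, rt
Reagents that add atoms: none
Why: MnO2 oxidation of a primary allylic alcohol stops at the enal and leaves the silyl ether and the olefin geometry untouched.

Step 4
Reactants: 4 (2E,6E)-8-(tert-butyldimethylsilyloxy)-2,6-dimethylocta-2,6-dienal
Product: 6 (4R,5E,9E)-11-(tert-butyldimethylsilyloxy)-5,9-dimethylundeca-1,5,9-trien-4-ol, via borinate ester 5 (not isolated)
Conditions: (+)-Ipc2BOMe, CH2=CHCH2MgBr, Et2O, 0 °C to rt; then 4, −78 °C; then 3 M NaOH, 30% H2O2, rt
Reagents that add atoms: allylmagnesium bromide, C=CC[Mg]Br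
Why: Brown allylboration through a closed chair transition state is reagent-controlled; the allylborane derived from (−)-α-pinene adds to the Re face of the α-methyl enal and sets C9 as R.

Step 5
Reactants: 6 (4R,5E,9E)-11-(tert-butyldimethylsilyloxy)-5,9-dimethylundeca-1,5,9-trien-4-ol
Product: 7 (4R,5E,9E)-11-(tert-butyldimethylsilyloxy)-5,9-dimethylundeca-1,5,9-trien-4-yl acetate
Conditions: Ac2O, pyridine, DMAP (cat.), CH2Cl2, rt
Reagents that add atoms: acetic anhydride, CC(=O)OC(C)=O
Why: DMAP-catalysed acetylation installs the C9 acetate of the target with retention at C9, so no later protecting-group exchange is needed there.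

Step 6
Reactants: 7 (4R,5E,9E)-11-(tert-butyldimethylsilyloxy)-5,9-dimethylundeca-1,5,9-trien-4-yl acetate; 8 methacrolein
Product: 9 (2E,5R,6E,10E)-5-acetoxy-12-(tert-butyldimethylsilyloxy)-2,6,10-trimethyldodeca-2,6,10-trienal
Conditions: 8 (10 equiv), second-generation Hoveyda–Grubbs catalyst RuCl2(H2IMes)(=CH-C6H4-2-O-i-Pr) (5 mol%), CH2Cl2, 40 °C
Reagents that add atoms: none
Why: Olefin cross-metathesis of a monosubstituted alkene with excess methacrolein gives the 2-methyl-2-enal with high E selectivity, while the trisubstituted olefins and the allylic acetate are too hindered to take part.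

Step 7
Reactants: 9 (2E,5R,6E,10E)-5-acetoxy-12-(tert-butyldimethylsilyloxy)-2,6,10-trimethyldodeca-2,6,10-trienal
Product: 10 (3E,6R,7E,11E)-13-(tert-butyldimethylsilyloxy)-3,7,11-trimethyltrideca-1,3,7,11-tetraen-6-yl acetate
Conditions: Ph3PCH3Br, KN(SiMe3)2, THF, 0 °C; then 9, −78 to 0 °C
Reagents that add atoms: methyltriphenylphosphonium bromide, [Br-].C[P+](c1ccccc1)(c1ccccc1)c1ccccc1
Why: Wittig methylenation of the enal is much faster than attack of the ylide on the acetate at low temperature and adds C14 as the terminus of a 1,3-diene.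

Step 8
Reactants: 10 (3E,6R,7E,11E)-13-(tert-butyldimethylsilyloxy)-3,7,11-trimethyltrideca-1,3,7,11-tetraen-6-yl acetate
Product: 12 (3E,6R,7E,11E)-13-(tert-butyldimethylsilyloxy)-1-hydroxy-3,7,11-trimethyltrideca-3,7,11-trien-6-yl acetate, via B-alkyl-9-BBN adduct 11 (not isolated)
Conditions: 9-BBN (1.3 equiv), THF, 0 °C to rt; then NaBO3·4H2O, H2O, rt
Reagents that add atoms: sodium perborate, [Na+].[Na+].O[B-]1(O)OO[B-](O)(O)OO1
Why: Hydroboration–oxidation with the bulky 9-BBN takes only the monosubstituted C13=C14 terminus of the diene, anti-Markovnikov, and the mild perborate oxidation spares the acetate.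

Step 9
Reactants: 12 (3E,6R,7E,11E)-13-(tert-butyldimethylsilyloxy)-1-hydroxy-3,7,11-trimethyltrideca-3,7,11-trien-6-yl acetate
Product: 13 (3E,6R,7E,11E)-1,13-dihydroxy-3,7,11-trimethyltrideca-3,7,11-trien-6-yl acetate
Conditions: HF·pyridine, pyridine, THF, 0 °C to rt
Reagents that add atoms: none
Why: Buffered fluoride desilylation cleaves the primary silyl ether without touching the secondary allylic acetate.

Step 10
Reactants: 13 (3E,6R,7E,11E)-1,13-dihydroxy-3,7,11-trimethyltrideca-3,7,11-trien-6-yl acetate
Product: 14 (2E,6E,8R,10E)-8-acetoxy-13-hydroxy-3,7,11-trimethyltrideca-2,6,10-trienal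
Conditions: MnO2 (20 equiv), CH2Cl2, rt
Reagents that add atoms: none
Why: MnO2 oxidises only the allylic C2 alcohol; the homoallylic C14 alcohol is not activated and remains, so no second protecting group is needed.

Step 11
Reactants: 15 methyl propiolate
Product: 17 methyl (Z)-2-(hydroxymethyl)-3-iodoprop-2-enoate, via aluminium iodoallenolate 16 (not isolated)
Conditions: Et2AlI (1.2 equiv), CH2Cl2, 0 °C; then (CH2O)n, 0 °C to rt; aqueous potassium sodium tartrate
Reagents that add atoms: diethylaluminium iodide, CC[Al](I)CC; formaldehyde (as paraformaldehyde), C=O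
Why: Halo-aldol (β-iodo Morita–Baylis–Hillman) reaction: conjugate addition of iodide gives the iodoallenolate, which is hydroxymethylated anti to iodine, so the kinetic product has iodine cis to the ester, the geometry needed for lactonisation.

Step 12
Reactants: 17 methyl (Z)-2-(hydroxymethyl)-3-iodoprop-2-enoate
Product: 18 methyl (E)-2-(bromomethyl)-3-iodoprop-2-enoate
Conditions: CBr4, PPh3, CH2Cl2, 0 °C
Reagents that add atoms: carbon tetrabromide, BrC(Br)(Br)Br
Why: Appel bromination converts the primary allylic alcohol under neutral conditions that do not isomerise the iodoalkene (iodine stays cis to the ester; the descriptor changes only by priority).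

Step 13
Reactants: 18 methyl (E)-2-(bromomethyl)-3-iodoprop-2-enoate; 19 sodium benzenesulfinate
Product: 20 methyl (E)-3-iodo-2-[(phenylsulfonyl)methyl]prop-2-enoate
Conditions: PhSO2Na (1.05 equiv), DMF, 0 °C to rt
Reagents that add atoms: none
Why: S-alkylation of the sulfinate at the primary allylic bromide (SN2) is far faster than vinylic substitution of iodide at low temperature, as in the standard preparation of 2-(sulfonylmethyl)acrylates.

Step 14
Reactants: 14 (2E,6E,8R,10E)-8-acetoxy-13-hydroxy-3,7,11-trimethyltrideca-2,6,10-trienal; 20 methyl (E)-3-iodo-2-[(phenylsulfonyl)methyl]prop-2-enoate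
Product: 23 (S)-5-[(1E,5E,7R,9E)-7-acetoxy-12-hydroxy-2,6,10-trimethyldodeca-1,5,9-trien-1-yl]-3-[(phenylsulfonyl)methyl]furan-2(5H)-one, via alkenylchromium reagent 21 (not isolated), via hydroxy ester 22 (not isolated)
Conditions: CrCl2 (4 equiv), (R)-N-[2-(4-isopropyl-4,5-dihydrooxazol-2-yl)-6-methylphenyl]methanesulfonamide (4.4 equiv), proton sponge (4.4 equiv), MeCN, rt; then NiCl2 (0.1 equiv), 14, 20 (2 equiv), rt; aqueous potassium sodium tartrate; PPTS (cat.), CH2Cl2, rt
Reagents that add atoms: none
Why: Nozaki–Hiyama–Kishi coupling: zerovalent nickel inserts into the C–I bond, transmetalation gives a trivalent alkenylchromium species that adds only to the aldehyde, the sulfonamide ligand on chromium directs attack to the Re face to set C2 as S, and the cis γ-hydroxy ester lactonises to the butenolide; the acetate, the sulfone and the free C14 alcohol are tolerated by organochromium reagents.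

Step 15
Reactants: 23 (S)-5-[(1E,5E,7R,9E)-7-acetoxy-12-hydroxy-2,6,10-trimethyldodeca-1,5,9-trien-1-yl]-3-[(phenylsulfonyl)methyl]furan-2(5H)-one
Product: 24 (S)-5-[(1E,5E,7R,9E)-7-acetoxy-12-iodo-2,6,10-trimethyldodeca-1,5,9-trien-1-yl]-3-[(phenylsulfonyl)methyl]furan-2(5H)-one
Conditions: I2, PPh3, imidazole, CH2Cl2, 0 °C
Reagents that add atoms: iodine, II
Why: Appel-type iodination of the primary alcohol proceeds by SN2 on the alkoxyphosphonium ion under near-neutral conditions, so the base-sensitive C2 centre, the allylic sulfone and the acetate are not disturbed.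

Step 16
Reactants: 24 (S)-5-[(1E,5E,7R,9E)-7-acetoxy-12-iodo-2,6,10-trimethyldodeca-1,5,9-trien-1-yl]-3-[(phenylsulfonyl)methyl]furan-2(5H)-one
Product: 25 (1R,2S,9R)-9-acetoxycembra-3E,7E,11E,15(17)-tetraen-16,2-olide (CNP0129197.1)
Conditions: (Bu3Sn)2 (1.5 equiv), degassed benzene (0.002 M), sunlamp irradiation, 80 °C
Reagents that add atoms: none
Why: Proposed new method: tributylstannyl radicals from photolysed hexabutylditin abstract iodine from C14, the nucleophilic primary radical adds to the electrophilic β-carbon C1 of the butenolide, and the resulting C15 radical expels PhSO2•, which the ditin traps to regenerate the stannyl radical; the closest known reaction types are intermolecular radical allylation with 2-(sulfonylmethyl)acrylates and tin-mediated radical macrocyclisation onto electron-poor alkenes. The 14-membered carbocycle closes in the 14-exo-trig mode, the acceptor carbon C15 staying outside the new ring. The new stereocenter C1 is controlled by C2: the radical adds to the butenolide face anti to the C2 alkenyl substituent, which gives the trans-fused lactone (1R). The step needs ring closure over oligomerisation and addition to the butenolide over the three trisubstituted olefins; high dilution, the absence of a hydrogen-atom donor (an unreacted radical is only returned to the iodide by iodine transfer) and the polarity match between the alkyl radical and the sole electron-poor alkene should secure both. Irreversible β-scission of the C17–S bond makes the closure productive and unveils the C15=C17 methylene only in this last, base-free event, so C2 cannot epimerise.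

**Compound list**

1 | geraniol | OC/C=C(\C)CCC=C(C)C | starting material
2 | geranyl tert-butyldimethylsilyl ether | CC(C)(C)[Si](C)(C)OC/C=C(\C)CCC=C(C)C | intermediate
3 | (2E,6E)-8-(tert-butyldimethylsilyloxy)-2,6-dimethylocta-2,6-dien-1-ol | CC(C)(C)[Si](C)(C)OC/C=C(\C)CC/C=C(\C)CO | intermediate
4 | (2E,6E)-8-(tert-butyldimethylsilyloxy)-2,6-dimethylocta-2,6-dienal | CC(C)(C)[Si](C)(C)OC/C=C(\C)CC/C=C(\C)C=O | intermediate
5 | diisopinocampheylborinate ester of alcohol 6 (not isolated) | CC(C)(C)[Si](C)(C)OC/C=C(\C)CC/C=C(\C)[C@H](OB([C@H]1C[C@H]2C[C@H](C2(C)C)[C@@H]1C)[C@H]1C[C@H]2C[C@H](C2(C)C)[C@@H]1C)CC=C | intermediate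
6 | (4R,5E,9E)-11-(tert-butyldimethylsilyloxy)-5,9-dimethylundeca-1,5,9-trien-4-ol | CC(C)(C)[Si](C)(C)OC/C=C(\C)CC/C=C(\C)[C@H](O)CC=C | intermediate
7 | (4R,5E,9E)-11-(tert-butyldimethylsilyloxy)-5,9-dimethylundeca-1,5,9-trien-4-yl acetate | CC(C)(C)[Si](C)(C)OC/C=C(\C)CC/C=C(\C)[C@H](OC(C)=O)CC=C | intermediate
8 | methacrolein | CC(=C)C=O | starting material
9 | (2E,5R,6E,10E)-5-acetoxy-12-(tert-butyldimethylsilyloxy)-2,6,10-trimethyldodeca-2,6,10-trienal | CC(C)(C)[Si](C)(C)OC/C=C(\C)CC/C=C(\C)[C@H](OC(C)=O)C/C=C(\C)C=O | intermediate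
10 | (3E,6R,7E,11E)-13-(tert-butyldimethylsilyloxy)-3,7,11-trimethyltrideca-1,3,7,11-tetraen-6-yl acetate | CC(C)(C)[Si](C)(C)OC/C=C(\C)CC/C=C(\C)[C@H](OC(C)=O)C/C=C(\C)C=C | intermediate
11 | B-alkyl-9-BBN adduct of 10, boron on C14 (not isolated) | CC(C)(C)[Si](C)(C)OC/C=C(\C)CC/C=C(\C)[C@H](OC(C)=O)C/C=C(\C)CCB1C2CCCC1CCC2 | intermediate
12 | (3E,6R,7E,11E)-13-(tert-butyldimethylsilyloxy)-1-hydroxy-3,7,11-trimethyltrideca-3,7,11-trien-6-yl acetate | CC(C)(C)[Si](C)(C)OC/C=C(\C)CC/C=C(\C)[C@H](OC(C)=O)C/C=C(\C)CCO | intermediate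
13 | (3E,6R,7E,11E)-1,13-dihydroxy-3,7,11-trimethyltrideca-3,7,11-trien-6-yl acetate | OC/C=C(\C)CC/C=C(\C)[C@H](OC(C)=O)C/C=C(\C)CCO | intermediate
14 | (2E,6E,8R,10E)-8-acetoxy-13-hydroxy-3,7,11-trimethyltrideca-2,6,10-trienal | O=C/C=C(\C)CC/C=C(\C)[C@H](OC(C)=O)C/C=C(\C)CCO | intermediate
15 | methyl propiolate | C#CC(=O)OC | starting material
16 | diethylaluminium 3-iodo-1-methoxyallenolate (not isolated) | COC(O[Al](CC)CC)=C=CI | intermediate
17 | methyl (Z)-2-(hydroxymethyl)-3-iodoprop-2-enoate (iodine cis to ester) | COC(=O)/C(CO)=C\I | intermediate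
18 | methyl (E)-2-(bromomethyl)-3-iodoprop-2-enoate (iodine cis to ester) | COC(=O)/C(CBr)=C\I | intermediate
19 | sodium benzenesulfinate | [Na+].[O-]S(=O)c1ccccc1 | starting material
20 | methyl (E)-3-iodo-2-[(phenylsulfonyl)methyl]prop-2-enoate (iodine cis to ester) | COC(=O)/C(CS(=O)(=O)c1ccccc1)=C\I | intermediate
21 | alkenylchromium dichloride derived from 20 (not isolated) | COC(=O)/C(CS(=O)(=O)c1ccccc1)=C\[Cr](Cl)Cl | intermediate
22 | methyl (2E,4S,5E,9E,11R,13E)-11-acetoxy-4,16-dihydroxy-6,10,14-trimethyl-2-[(phenylsulfonyl)methyl]hexadeca-2,5,9,13-tetraenoate (not isolated) | COC(=O)/C(CS(=O)(=O)c1ccccc1)=C\[C@@H](O)/C=C(\C)CC/C=C(\C)[C@H](OC(C)=O)C/C=C(\C)CCO | intermediate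
23 | (S)-5-[(1E,5E,7R,9E)-7-acetoxy-12-hydroxy-2,6,10-trimethyldodeca-1,5,9-trien-1-yl]-3-[(phenylsulfonyl)methyl]furan-2(5H)-one | O=C1O[C@@H](/C=C(\C)CC/C=C(\C)[C@H](OC(C)=O)C/C=C(\C)CCO)C=C1CS(=O)(=O)c1ccccc1 | intermediate
24 | (S)-5-[(1E,5E,7R,9E)-7-acetoxy-12-iodo-2,6,10-trimethyldodeca-1,5,9-trien-1-yl]-3-[(phenylsulfonyl)methyl]furan-2(5H)-one | O=C1O[C@@H](/C=C(\C)CC/C=C(\C)[C@H](OC(C)=O)C/C=C(\C)CCI)C=C1CS(=O)(=O)c1ccccc1 | intermediate
25 | (1R,2S,9R)-9-acetoxycembra-3E,7E,11E,15(17)-tetraen-16,2-olide (CNP0129197.1) | C=C1C(=O)O[C@H]2/C=C(\C)CC/C=C(\C)[C@H](OC(C)=O)C/C=C(\C)CC[C@H]12 | target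

**Step count and risks**

Total: 16 steps. Longest linear sequence: 13 steps (steps 1–10 and 14–16 from geraniol); the iodoacrylate branch is 3 steps (11–13).

Steps most likely to fail:

1. Step 16. Addition of the primary radical to a β,γ-disubstituted butenolide carbon may be too slow, so that oligomerisation, E/Z leakage at C11=C12 through reversible 3-exo closure of the homoallylic C14 radical, or attack syn to the C2 substituent take over.

2. Step 14. The allylic sulfone may lose sulfinate under the low-valent nickel and chromium species, or the ligand may give weak facial control with this α-branched, cis-ester alkenylchromium reagent. The fallback brings the sulfone in after the coupling. Enal 14 is coupled under the same chromium/nickel conditions with iodo alcohol 17, through the alkenylchromium reagent F1 and the hydroxy ester F2, to give the diol butenolide (S)-5-[(1E,5E,7R,9E)-7-acetoxy-12-hydroxy-2,6,10-trimethyldodeca-1,5,9-trien-1-yl]-3-(hydroxymethyl)furan-2(5H)-one F3. Double Appel iodination (I2, PPh3, imidazole) gives the diiodide F4, and one equivalent of PhSO2Na in DMF at −20 °C displaces only the far more reactive allylic iodide. The fallback sets out from 14 (with 17) and returns to the route at 24.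

3. Step 11. Polymeric formaldehyde may react too slowly, so that the iodoallenolate is simply protonated, or the kinetic adduct may equilibrate to the isomer with iodine trans to the ester. The fallback introduces sulfur at the allenolate stage and needs no formaldehyde, bromide or sulfinate displacement. Methyl propiolate 15 is treated with Me3SiI in CH2Cl2 at −78 °C to give the silyl iodoallenolate 1-iodo-3-methoxy-3-(trimethylsilyloxy)propa-1,2-diene F5, which is alkylated anti to iodine with chloromethyl phenyl sulfide and ZnBr2 (phenylthiomethylation of a silyl ketene acetal) to give methyl (E)-3-iodo-2-[(phenylsulfanyl)methyl]prop-2-enoate F6; oxidation with mCPBA (2.2 equiv) gives the sulfone. The fallback sets out from 15 and returns to the route at 20.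

Further compounds
F1 | step 14 | alkenylchromium dichloride derived from 17 (not isolated) | COC(=O)/C(CO)=C\[Cr](Cl)Cl
F2 | step 14 | methyl (2Z,4S,5E,9E,11R,13E)-11-acetoxy-4,16-dihydroxy-2-(hydroxymethyl)-6,10,14-trimethylhexadeca-2,5,9,13-tetraenoate (not isolated) | COC(=O)/C(CO)=C\[C@@H](O)/C=C(\C)CC/C=C(\C)[C@H](OC(C)=O)C/C=C(\C)CCO
F3 | step 14 | (S)-5-[(1E,5E,7R,9E)-7-acetoxy-12-hydroxy-2,6,10-trimethyldodeca-1,5,9-trien-1-yl]-3-(hydroxymethyl)furan-2(5H)-one | O=C1O[C@@H](/C=C(\C)CC/C=C(\C)[C@H](OC(C)=O)C/C=C(\C)CCO)C=C1CO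
F4 | step 14 | (S)-5-[(1E,5E,7R,9E)-7-acetoxy-12-iodo-2,6,10-trimethyldodeca-1,5,9-trien-1-yl]-3-(iodomethyl)furan-2(5H)-one | O=C1O[C@@H](/C=C(\C)CC/C=C(\C)[C@H](OC(C)=O)C/C=C(\C)CCI)C=C1CI
F5 | step 11 | 1-iodo-3-methoxy-3-(trimethylsilyloxy)propa-1,2-diene (not isolated) | COC(O[Si](C)(C)C)=C=CI
F6 | step 11 | methyl (E)-3-iodo-2-[(phenylsulfanyl)methyl]prop-2-enoate (iodine cis to ester) | COC(=O)/C(CSc1ccccc1)=C\I
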